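**Retrosynthetic overview**
- The target acid comes from its benzyl ester by hydrogenolysis, because the depside ester would not survive a hydrolytic deprotection.
- Key step: the depside carbonyl is not taken from a benzoic acid. One Pd-catalysed three-component aryloxycarbonylation joins 2-iodo-1,5-dimethoxy-3-pentylbenzene, CO and benzyl olivetolate (at its 4-OH), making the aryl–C(=O) and C(=O)–OAr bonds together.
- The aryl iodide comes from olivetol dimethyl ether by regioselective C–H iodination; benzyl olivetolate comes from olivetolic acid by carboxylate-selective benzylation.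
- No ring is formed: both benzene rings are bought intact.

Assumption: the target SMILES has no stereocentre or stereogenic axis, so the compound is achiral and "single enantiomer" needs no stereocontrol; olivetol dimethyl ether and olivetolic acid are taken as commercial.

**Route**

Step 1
Reactants: 1 1,3-dimethoxy-5-pentylbenzene (olivetol dimethyl ether)
Product: 2 2-iodo-1,5-dimethoxy-3-pentylbenzene
Conditions: NIS (1.05 equiv), TFA (10 mol%), MeCN, 0 °C → rt, dark
Reagents that add atoms: N-iodosuccinimide (NIS), O=C1CCC(=O)N1I
Why: Electrophilic aromatic iodination (SEAr) goes to the two equivalent positions para to one OMe and ortho to the other (C4/C6), the pattern known for halogenation and formylation of 5-alkylresorcinol dimethyl ethers, and 1.05 equiv of NIS limits di-iodination; no stereocentre is formed.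

Step 2
Reactants: 3 2,4-dihydroxy-6-pentylbenzoic acid (olivetolic acid)
Product: 5 benzyl 2,4-dihydroxy-6-pentylbenzoate, via potassium olivetolate 4 (not isolated)
Conditions: KHCO3 (1.2 equiv), BnBr (1.05 equiv), DMF, rt, 16 h
Reagents that add atoms: benzyl bromide, BrCc1ccccc1
Why: Chemoselective SN2 O-alkylation of a carboxylate: bicarbonate deprotonates only the CO2H and not the phenols, so carboxylate 4 is the only nucleophile for BnBr, and room temperature avoids decarboxylation of the β-resorcylic acid.

Step 3
Reactants: 2 2-iodo-1,5-dimethoxy-3-pentylbenzene (1.0 equiv), 5 benzyl 2,4-dihydroxy-6-pentylbenzoate (1.2 equiv)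
Product: 8 benzyl 4-[(2,4-dimethoxy-6-pentylbenzoyl)oxy]-2-hydroxy-6-pentylbenzoate, via arylpalladium(II) iodide complex 6 (not isolated), via aroylpalladium(II) iodide complex 7 (not isolated)
Conditions: Pd(OAc)2 (5 mol%), Xantphos (6 mol%), Et3N (3 equiv), CO (1 atm, balloon), toluene, 90 °C
Reagents that add atoms: carbon monoxide, [C-]#[O+]
Why: Pd-catalysed three-component aryloxycarbonylation (Heck-type carbonylative esterification): oxidative addition of the C–I bond gives 6, CO insertion gives acyl complex 7, and the free, more acidic 4-OH of 5 (the 2-OH is tied up in an H-bond to the benzyl ester) captures the acyl group as its ammonium phenoxide, wide-bite-angle Xantphos favouring acyl C–O bond formation at 1 atm CO; the reaction class is known but untested on this di-ortho-substituted pair.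

Step 4
Reactants: 8 benzyl 4-[(2,4-dimethoxy-6-pentylbenzoyl)oxy]-2-hydroxy-6-pentylbenzoate
Product: 9 4-[(2,4-dimethoxy-6-pentylbenzoyl)oxy]-2-hydroxy-6-pentylbenzoic acid (target, CNP0139062.0)
Conditions: H2 (1 atm), 10% Pd/C, EtOAc, rt
Reagents that add atoms: none
Why: Catalytic hydrogenolysis of the benzyl ester (O-debenzylation) is orthogonal to the diaryl ester, the methyl ethers and the phenol, so the free acid is released without touching the depside linkage.

**Compound list**
1 | 1,3-dimethoxy-5-pentylbenzene (olivetol dimethyl ether) | CCCCCc1cc(OC)cc(OC)c1 | starting material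
2 | 2-iodo-1,5-dimethoxy-3-pentylbenzene | CCCCCc1cc(OC)cc(OC)c1I | intermediate
3 | 2,4-dihydroxy-6-pentylbenzoic acid (olivetolic acid) | CCCCCc1cc(O)cc(O)c1C(=O)O | starting material
4 | potassium olivetolate (potassium 2,4-dihydroxy-6-pentylbenzoate; formed in the flask) | CCCCCc1cc(O)cc(O)c1C(=O)[O-].[K+] | intermediate
5 | benzyl 2,4-dihydroxy-6-pentylbenzoate | CCCCCc1cc(O)cc(O)c1C(=O)OCc1ccccc1 | intermediate
6 | arylpalladium(II) iodide complex [(2,4-dimethoxy-6-pentylphenyl)Pd(I)(Xantphos); formed in the flask; ligand written as a separate SMILES component] | CCCCCc1cc(OC)cc(OC)c1[Pd]I.CC1(C)c2cccc(P(c3ccccc3)c3ccccc3)c2Oc2c(P(c3ccccc3)c3ccccc3)cccc21 | intermediate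
7 | aroylpalladium(II) iodide complex [(2,4-dimethoxy-6-pentylbenzoyl)Pd(I)(Xantphos); formed in the flask; ligand written as a separate SMILES component] | CCCCCc1cc(OC)cc(OC)c1C(=O)[Pd]I.CC1(C)c2cccc(P(c3ccccc3)c3ccccc3)c2Oc2c(P(c3ccccc3)c3ccccc3)cccc21 | intermediate
8 | benzyl 4-[(2,4-dimethoxy-6-pentylbenzoyl)oxy]-2-hydroxy-6-pentylbenzoate | CCCCCc1cc(OC(=O)c2c(CCCCC)cc(OC)cc2OC)cc(O)c1C(=O)OCc1ccccc1 | intermediate
9 | 4-[(2,4-dimethoxy-6-pentylbenzoyl)oxy]-2-hydroxy-6-pentylbenzoic acid | CCCCCc1cc(OC(=O)c2c(CCCCC)cc(OC)cc2OC)cc(O)c1C(=O)O | target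

**Step count**
Total steps: 4. Longest linear sequence: 3 steps (1 → 2 → 8 → 9, or equally 3 → 5 → 8 → 9).

**Three steps most likely to fail, with fallbacks**

Step 3 (highest risk). The di-ortho-substituted acyl-palladium may be captured too slowly by the weakly nucleophilic phenol, giving hydrodeiodination back to 1 or stalled conversion. The fallback gives up the carbonylative coupling for stepwise acylation. It sets out from 2: iodine–magnesium exchange (i-PrMgCl·LiCl, THF, 0 °C → rt) gives 2,4-dimethoxy-6-pentylphenylmagnesium chloride F1. Carboxylation with CO2 and work-up with aq. HCl gives 2,4-dimethoxy-6-pentylbenzoic acid F2. Treating F2 and 5 with TFAA in toluene at rt forms 2,4-dimethoxy-6-pentylbenzoic trifluoroacetic anhydride F3 in the flask, which acylates the 4-OH of 5. The fallback comes back to the route at 8.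

Step 1. Acid-promoted iodination of a very electron-rich arene is reversible, so the 2-iodo isomer (between the two OMe groups) or di-iodide could contaminate 2. The fallback fixes the regiochemistry by an irreversible bromination and brings in iodine through an organolithium. It sets out from 1: NBS (1.0 equiv, MeCN, 0 °C) gives 2-bromo-1,5-dimethoxy-3-pentylbenzene F4. Bromine–lithium exchange (n-BuLi, THF, −78 °C) gives 2,4-dimethoxy-6-pentylphenyllithium F5, which is quenched with I2. The fallback comes back to the route at 2.

Step 2. Partial O-benzylation of the 4-OH or decarboxylation of 3 could erode the yield of 5. The fallback avoids an alkylating agent and makes the ester by acyl substitution on a cyclic acetonide. It sets out from 3: acetone/TFAA/TFA (0 °C → rt) gives 7-hydroxy-2,2-dimethyl-5-pentyl-4H-1,3-benzodioxin-4-one F6. Ring-opening with benzyl alcohol/NaH (THF, 0 → 50 °C, then aq. NH4Cl) expels acetone and gives the benzyl salicylate. The fallback comes back to the route at 5.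

**Further compounds**
F1 | step 3 | 2,4-dimethoxy-6-pentylphenylmagnesium chloride | CCCCCc1cc(OC)cc(OC)c1[Mg]Cl
F2 | step 3 | 2,4-dimethoxy-6-pentylbenzoic acid | CCCCCc1cc(OC)cc(OC)c1C(=O)O
F3 | step 3 | 2,4-dimethoxy-6-pentylbenzoic trifluoroacetic anhydride | CCCCCc1cc(OC)cc(OC)c1C(=O)OC(=O)C(F)(F)F
F4 | step 1 | 2-bromo-1,5-dimethoxy-3-pentylbenzene | CCCCCc1cc(OC)cc(OC)c1Br
F5 | step 1 | 2,4-dimethoxy-6-pentylphenyllithium | [Li]c1c(CCCCC)cc(OC)cc1OC
F6 | step 2 | 7-hydroxy-2,2-dimethyl-5-pentyl-4H-1,3-benzodioxin-4-one | CCCCCc1cc(O)cc2OC(C)(C)OC(=O)c12
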